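## Retrosynthetic overview

1. Target locants: C1 = C(OH)(CH2OBz), C2 = CH(OAc), C3 and C6 = CH(OBz), C4=C5, C7 = CH2OBz. The target comes from acetylation of the C2–OH of a C1/C2 cis-diol, which comes from C2–OH-directed epoxidation of a C1=C7 methylidene and benzoate opening of the spiro-oxirane at C7.
2. The cyclohexene (C4=C5, the only carbocycle) comes from ring-closing metathesis of an acyclic triene.
3. The triene comes from a nickel/chromium-catalysed asymmetric alkenyl iodide–aldehyde coupling that forms C1–C2, joining fragment A (C5–C6–C1–C7, a 2-iodo-1,4-dienyl benzoate) and fragment B (C2–C3–C4, (R)-2-(benzoyloxy)but-3-enal).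
4. Fragment A comes from the acrolein geminal dibenzoate and an alkynyltrifluoroborate by a new iridium-catalysed enantioselective allylic alkynylation (forms C1–C6, sets C6), then α-hydrostannation and iodination. Fragment B comes from (R)-but-3-ene-1,2-diol.
5. Ring order: the carbocycle is closed by metathesis after the fragment union; a transient spiro-oxirane is then formed and opened in one flask.

In the two ligand-controlled steps (2 and 9) the ligand antipode that gives the drawn configuration is the one used; the first run shows which it is.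

## Route

Step 1
Reactants: 1 acrolein
Product: 2 prop-2-ene-1,1-diyl dibenzoate
Conditions: Bz2O (1.0 equiv), conc. H2SO4 (1 mol %), CH2Cl2, 0 °C to rt
Reagents that add atoms: benzoic anhydride, O=C(c1ccccc1)OC(=O)c1ccccc1
Why: Acid-catalysed acylal formation (1,1-diacylation of an aldehyde by an anhydride) converts the enal into the allylic geminal diester without forming a stereocentre.

Step 2
Reactants: 2 prop-2-ene-1,1-diyl dibenzoate; 3 potassium trifluoro[(trimethylsilyl)ethynyl]borate
Product: 5 (S)-pent-1-en-4-yn-3-yl benzoate, via silyl alkyne 4 (not isolated)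
Conditions: 2 (1.3 equiv), 3 (1.0 equiv), [Ir(cod)Cl]2 (3 mol %), BINOL-derived N-(dibenzo[b,f]azepin-5-yl)phosphoramidite (P,olefin ligand, 12 mol %; antipode giving (S)-4), KHF2 (1.0 equiv), Bu4NBr (10 mol %), 1,4-dioxane, 25 °C; then Bu4NF (1.1 equiv), AcOH (1.5 equiv), THF, 0 °C
Reagents that add atoms: none
Why: Proposed new method: iridium-catalysed enantioselective allylic alkynylation of an aldehyde-derived geminal dibenzoate, in which the iridium–(P,olefin) catalyst ionises one benzoate of 2 (helped by the geminal acyloxy group) to a 1-(benzoyloxy)allyl iridium electrophile and the alkynyltrifluoroborate attacks the oxygen-bearing, more cation-stabilised terminus on the face left open by the ligand, giving the branched ester and setting the S stereocentre (target C6), the closest known reaction type being iridium-catalysed enantioselective alkynylation of branched allylic alcohols with potassium alkynyltrifluoroborates (together with palladium-catalysed asymmetric substitution of allylic geminal diacetates at the acyloxy-bearing carbon), after which buffered fluoride protodesilylates the alkyne without touching the benzoate.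

Step 3
Reactants: 5 (S)-pent-1-en-4-yn-3-yl benzoate
Product: 6 (S)-2-(tributylstannyl)penta-1,4-dien-3-yl benzoate
Conditions: Bu3SnH (1.3 equiv), Mo(CO)3(CNtBu)3 (2 mol %), hydroquinone (10 mol %), THF, 55 °C
Reagents that add atoms: tributyltin hydride, CCCC[SnH](CCCC)CCCC
Why: Molybdenum-catalysed hydrostannation of terminal propargylic esters is α-selective (tin on the internal carbon), giving the 1,1-disubstituted alkenylstannane while leaving the vinyl group and the stereocentre untouched.

Step 4
Reactants: 6 (S)-2-(tributylstannyl)penta-1,4-dien-3-yl benzoate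
Product: 7 (S)-2-iodopenta-1,4-dien-3-yl benzoate (fragment A)
Conditions: I2 (1.05 equiv), CH2Cl2, 0 °C, dark
Reagents that add atoms: iodine, II
Why: Iododestannylation (ipso electrophilic substitution of the alkenyl–tin bond) gives the 2-iodo-1-alkene needed for the nickel/chromium coupling, with the stereocentre untouched.

Step 5
Reactants: 8 (R)-but-3-ene-1,2-diol
Product: 9 (R)-1-[(tert-butyldimethylsilyl)oxy]but-3-en-2-ol
Conditions: TBSCl (1.05 equiv), imidazole (2.2 equiv), CH2Cl2, −20 to 0 °C
Reagents that add atoms: tert-butyldimethylsilyl chloride, CC(C)(C)[Si](C)(C)Cl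
Why: Sterically controlled silylation selects the primary hydroxyl of the 1,2-diol (standard mono-silyl protection), and the stereocentre comes from the starting material.

Step 6
Reactants: 9 (R)-1-[(tert-butyldimethylsilyl)oxy]but-3-en-2-ol
Product: 10 (R)-1-[(tert-butyldimethylsilyl)oxy]but-3-en-2-yl benzoate
Conditions: BzCl (1.2 equiv), pyridine, DMAP (5 mol %), CH2Cl2, 0 °C to rt
Reagents that add atoms: benzoyl chloride, O=C(Cl)c1ccccc1
Why: DMAP-catalysed acylation of the secondary allylic alcohol installs the benzoate that becomes the C3 ester of the target, with retention at the stereocentre.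

Step 7
Reactants: 10 (R)-1-[(tert-butyldimethylsilyl)oxy]but-3-en-2-yl benzoate
Product: 11 (R)-1-hydroxybut-3-en-2-yl benzoate
Conditions: HF·pyridine, THF–pyridine, 0 °C
Reagents that add atoms: none
Why: Fluoride desilylation under mildly acidic buffering frees the primary alcohol while suppressing 1,2-benzoyl migration, which basic fluoride would promote.

Step 8
Reactants: 11 (R)-1-hydroxybut-3-en-2-yl benzoate
Product: 12 (R)-1-oxobut-3-en-2-yl benzoate (fragment B)
Conditions: Dess–Martin periodinane (1.2 equiv), CH2Cl2, 0 °C, 30 min; silica plug, used at once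
Reagents that add atoms: none
Why: Dess–Martin oxidation is base-free, so the epimerisable α-benzoyloxy β,γ-unsaturated aldehyde is obtained without racemisation or conjugation if used immediately.

Step 9
Reactants: 7 (S)-2-iodopenta-1,4-dien-3-yl benzoate; 12 (R)-1-oxobut-3-en-2-yl benzoate
Product: 13 (3R,4R,6S)-4-hydroxy-5-methylideneocta-1,7-diene-3,6-diyl dibenzoate
Conditions: CrCl2 (10 mol %), N-[2-(4-isopropyl-4,5-dihydrooxazol-2-yl)-6-methoxyphenyl]methanesulfonamide (11 mol %; ligand antipode chosen to give 13), proton sponge (11 mol %), NiCl2(2,9-dimethyl-1,10-phenanthroline) (2 mol %), Mn (2 equiv), Cp2ZrCl2 (1.1 equiv), LiCl (2 equiv), MeCN, rt, 12 added last; aqueous work-up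
Reagents that add atoms: none
Why: Catalytic asymmetric Nozaki–Hiyama–Kishi coupling, in which zerovalent nickel inserts into the C–I bond of 7, the alkenyl group passes to the chiral sulfonamide complex of trivalent chromium and adds to the Re face of aldehyde 12 under ligand control, forming the C1–C2 bond and setting the new carbinol centre as R (target C2, syn to the C3 benzoate), 2-halo-1-alkenes being standard partners for this exo-methylene carbinol synthesis.

Step 10
Reactants: 13 (3R,4R,6S)-4-hydroxy-5-methylideneocta-1,7-diene-3,6-diyl dibenzoate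
Product: 14 (1S,4R,5R)-5-hydroxy-6-methylidenecyclohex-2-ene-1,4-diyl dibenzoate
Conditions: second-generation Grubbs catalyst RuCl2(H2IMes)(PCy3)(=CHPh) (5 mol %), 1,4-benzoquinone (10 mol %), CH2Cl2 (5 mM), 40 °C
Reagents that add atoms: none
Why: Ring-closing metathesis can only join the two monosubstituted vinyl groups into the six-membered ring (the 1,1-disubstituted methylidene is a spectator and would only give strained small rings), so the cis C4=C5 alkene forms with all stereocentres untouched.

Step 11
Reactants: 14 (1S,4R,5R)-5-hydroxy-6-methylidenecyclohex-2-ene-1,4-diyl dibenzoate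
Product: 16 [(1S,2S,3R,6S)-3,6-bis(benzoyloxy)-1,2-dihydroxycyclohex-4-en-1-yl]methyl benzoate, via spiro-epoxide 15 (not isolated)
Conditions: VO(acac)2 (5 mol %), t-BuOOH (1.1 equiv, decane), CH2Cl2, 0 °C; then Ti(OiPr)4 (1.5 equiv), PhCO2H (1.5 equiv), rt
Reagents that add atoms: tert-butyl hydroperoxide, CC(C)(C)OO; benzoic acid, OC(=O)c1ccccc1
Why: Vanadium-catalysed hydroxyl-directed epoxidation (Sharpless-type) delivers oxygen to the exocyclic alkene on the face of the pseudo-axial allylic hydroxyl, which is also the face opposite both benzoates, setting the quaternary C1 centre, and titanium-mediated opening of the resulting 2,3-epoxy alcohol by benzoic acid occurs at the unsubstituted CH2 (C-3 type selectivity) without touching that centre.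

Step 12
Reactants: 16 [(1S,2S,3R,6S)-3,6-bis(benzoyloxy)-1,2-dihydroxycyclohex-4-en-1-yl]methyl benzoate
Product: 17 [(1R,2S,3R,6S)-2-(acetyloxy)-3,6-bis(benzoyloxy)-1-hydroxycyclohex-4-en-1-yl]methyl benzoate (target, CNP0148821.1)
Conditions: Ac2O (1.5 equiv), pyridine, DMAP (5 mol %), CH2Cl2, 0 °C
Reagents that add atoms: acetic anhydride, CC(=O)OC(C)=O
Why: DMAP-catalysed acetylation acylates the secondary hydroxyl and leaves the hindered tertiary hydroxyl free, and at 0 °C it is faster than benzoyl migration.

## Compound list

1 | acrolein (prop-2-enal) | C=CC=O | starting material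
2 | prop-2-ene-1,1-diyl dibenzoate | C=CC(OC(=O)c1ccccc1)OC(=O)c1ccccc1 | intermediate
3 | potassium trifluoro[(trimethylsilyl)ethynyl]borate | C[Si](C)(C)C#C[B-](F)(F)F.[K+] | starting material
4 | (S)-5-(trimethylsilyl)pent-1-en-4-yn-3-yl benzoate | C=C[C@H](OC(=O)c1ccccc1)C#C[Si](C)(C)C | intermediate
5 | (S)-pent-1-en-4-yn-3-yl benzoate | C=C[C@H](OC(=O)c1ccccc1)C#C | intermediate
6 | (S)-2-(tributylstannyl)penta-1,4-dien-3-yl benzoate | C=C[C@H](OC(=O)c1ccccc1)C(=C)[Sn](CCCC)(CCCC)CCCC | intermediate
7 | (S)-2-iodopenta-1,4-dien-3-yl benzoate | C=C[C@H](OC(=O)c1ccccc1)C(I)=C | intermediate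
8 | (R)-but-3-ene-1,2-diol | OC[C@H](O)C=C | starting material
9 | (R)-1-[(tert-butyldimethylsilyl)oxy]but-3-en-2-ol | CC(C)(C)[Si](C)(C)OC[C@H](O)C=C | intermediate
10 | (R)-1-[(tert-butyldimethylsilyl)oxy]but-3-en-2-yl benzoate | CC(C)(C)[Si](C)(C)OC[C@H](OC(=O)c1ccccc1)C=C | intermediate
11 | (R)-1-hydroxybut-3-en-2-yl benzoate | OC[C@H](OC(=O)c1ccccc1)C=C | intermediate
12 | (R)-1-oxobut-3-en-2-yl benzoate | O=C[C@H](OC(=O)c1ccccc1)C=C | intermediate
13 | (3R,4R,6S)-4-hydroxy-5-methylideneocta-1,7-diene-3,6-diyl dibenzoate | C=C[C@H](OC(=O)c1ccccc1)C(=C)[C@@H](O)[C@H](OC(=O)c1ccccc1)C=C | intermediate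
14 | (1S,4R,5R)-5-hydroxy-6-methylidenecyclohex-2-ene-1,4-diyl dibenzoate | O[C@H]1[C@H](OC(=O)c2ccccc2)C=C[C@H](OC(=O)c2ccccc2)C1=C | intermediate
15 | (3S,4S,7R,8S)-8-hydroxy-1-oxaspiro[2.5]oct-5-ene-4,7-diyl dibenzoate | O[C@H]1[C@H](OC(=O)c2ccccc2)C=C[C@H](OC(=O)c2ccccc2)[C@]12CO2 | intermediate
16 | [(1S,2S,3R,6S)-3,6-bis(benzoyloxy)-1,2-dihydroxycyclohex-4-en-1-yl]methyl benzoate | O[C@H]1[C@H](OC(=O)c2ccccc2)C=C[C@H](OC(=O)c2ccccc2)[C@]1(O)COC(=O)c1ccccc1 | intermediate
17 | [(1R,2S,3R,6S)-2-(acetyloxy)-3,6-bis(benzoyloxy)-1-hydroxycyclohex-4-en-1-yl]methyl benzoate | CC(=O)O[C@H]1[C@H](OC(=O)c2ccccc2)C=C[C@H](OC(=O)c2ccccc2)[C@]1(O)COC(=O)c1ccccc1 | target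

## Step count and risks

Total step count: 12. Longest linear sequence: 8 (steps 1–4 then 9–12; the other branch, steps 5–8 then 9–12, is equally long).

Steps most likely to fail:

(a) Step 2, the proposed iridium alkynylation of the acylal. The electrophile class is untested: a racemic background reaction through the acyloxy-stabilised cation, attack at the CH2 terminus (linear enol benzoate) or a second ionisation of the product could erode yield or ee. The fallback uses known chemistry, sets out from acrolein 1 and comes back to the route at 4. Zinc–ProPhenol-catalysed addition of trimethylsilylacetylene to 1 (Me2Zn, the ProPhenol antipode that gives the S alcohol, toluene, 4 °C) gives (S)-5-(trimethylsilyl)pent-1-en-4-yn-3-ol F1. Benzoylation (BzCl, pyridine, DMAP, CH2Cl2) then gives 4, which is desilylated with Bu4NF/AcOH exactly as in the second stage of step 2 to give 5.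

(b) Step 9, the fragment union. The required carbinol epimer is the anti-Felkin one, so the chromium ligand must override the bias of the α-benzoyloxy aldehyde. In addition, the alkenyl-chromium carries a β-benzoyloxy group (possible elimination to a vinylallene), zerovalent nickel could ionise the bis-allylic benzoate, and 12 is epimerisable. The fallback sets out from stannane 6 and aldehyde 12 and comes back at 13. Pinnick oxidation of 12 (NaClO2, NaH2PO4, 2-methylbut-2-ene, t-BuOH–H2O) gives (R)-2-(benzoyloxy)but-3-enoic acid F2. Oxalyl chloride with catalytic DMF gives (R)-2-(benzoyloxy)but-3-enoyl chloride F3. Stille acylation of 6 with F3 (Pd2(dba)3, tri(2-furyl)phosphine, toluene, 50 °C) gives (3S,6R)-4-methylidene-5-oxoocta-1,7-diene-3,6-diyl dibenzoate F4. Luche reduction (NaBH4, CeCl3·7H2O, MeOH, −78 °C) then gives 13; in a ketone reduction the polar Felkin–Anh preference is the syn isomer that is needed, and a CBS reduction can reinforce it. This route avoids the organochromium intermediate and turns the substrate bias in favour of the required stereochemistry.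

(c) Step 11, the directed epoxidation and benzoate opening. Facial selectivity on the exocyclic alkene, titanium-promoted benzoyl migration to the adjacent free hydroxyl, or opening at the tertiary carbon could give mixtures. The fallback sets out from 14 and comes back at 16. Hydrogen-bond-directed dihydroxylation with stoichiometric OsO4 and TMEDA (CH2Cl2, −78 °C) adds to the exocyclic alkene on the hydroxyl face and gives the cyclic osmate ester–TMEDA chelate F5. Cleavage with aqueous Na2SO3 gives (1R,4S,5S,6S)-5,6-dihydroxy-5-(hydroxymethyl)cyclohex-2-ene-1,4-diyl dibenzoate F6. Selective benzoylation of the primary hydroxyl (BzCl 1.05 equiv, 2,4,6-collidine, CH2Cl2, −40 °C) then gives 16.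

## Further compounds

F1 | step 2 | (S)-5-(trimethylsilyl)pent-1-en-4-yn-3-ol | C=C[C@H](O)C#C[Si](C)(C)C
F2 | step 9 | (R)-2-(benzoyloxy)but-3-enoic acid | OC(=O)[C@H](OC(=O)c1ccccc1)C=C
F3 | step 9 | (R)-2-(benzoyloxy)but-3-enoyl chloride | O=C(Cl)[C@H](OC(=O)c1ccccc1)C=C
F4 | step 9 | (3S,6R)-4-methylidene-5-oxoocta-1,7-diene-3,6-diyl dibenzoate | C=C[C@H](OC(=O)c1ccccc1)C(=C)C(=O)[C@H](OC(=O)c1ccccc1)C=C
F5 | step 11 | cyclic osmate ester of triol F6 across the C1 and CH2 oxygens, TMEDA chelate | O[C@H]1[C@H](OC(=O)c2ccccc2)C=C[C@H](OC(=O)c2ccccc2)[C@]13CO[Os](=O)(=O)O3.CN(C)CCN(C)C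
F6 | step 11 | (1R,4S,5S,6S)-5,6-dihydroxy-5-(hydroxymethyl)cyclohex-2-ene-1,4-diyl dibenzoate | O[C@H]1[C@H](OC(=O)c2ccccc2)C=C[C@H](OC(=O)c2ccccc2)[C@]1(O)CO
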